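**Retrosynthetic overview**

- Isoangustone A is cut at C1''–C2'' and C1'''–C2'''. The prenyl CH2 on C6 of ring A is ortho to O5 and the prenyl CH2 on C5' of ring B is ortho to O4', so each can be the exocyclic carbon of an ortho-quinone methide that takes a 2-methylprop-1-enyl group from boron.
- Both quinone methides come from one bis(ortho-hydroxybenzyl alcohol). O7 and O3' carry MOM groups, so each ring offers boron a single phenol/CH2OH pair and ring B has no free catechol; both MOM groups fall in the last step.
- Ring A CH2OH: iodination at C6, ortho to the chelated 5-OH of the isoflavone, then Stille hydroxymethylation. Ring B CH2OH: reduction of a formyl group brought in with the ring B boronate, whose chelated phenol also differentiates the two catechol oxygens.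
- Isoflavone core by Suzuki–Miyaura coupling of a 3-iodochromone with the ring B boronate. Rings A and B are bought as arenes, ring C (the pyranone) is closed in step 3 from a symmetric 2,6-dihydroxyaryl enaminone, and no ring is closed afterwards.

Key step: step 10

Remark: O7 is deliberately kept as its MOM ether through the key step; 5-bromo-2,3-dihydroxybenzaldehyde, (tributylstannyl)methanol, benzyltrimethylammonium dichloroiodate and (2-methylprop-1-en-1-yl)boronic acid are taken as purchased.

**Route**

Step 1
Reactants: 1 1-(2,4,6-trihydroxyphenyl)ethanone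
Product: 2 1-[2,6-dihydroxy-4-(methoxymethoxy)phenyl]ethanone
Conditions: MOMCl (1.0 equiv), i-Pr2NEt (1.2 equiv), CH2Cl2/THF, 0 °C
Reagents that add atoms: chloromethyl methyl ether, COCCl
Why: Williamson-type O-alkylation should go to the 4-OH, the only phenol not hydrogen-bonded to the acetyl carbonyl and the most acidic one, so the two equivalent ortho phenols stay free.

Step 2
Reactants: 2 1-[2,6-dihydroxy-4-(methoxymethoxy)phenyl]ethanone
Product: 3 (E)-1-[2,6-dihydroxy-4-(methoxymethoxy)phenyl]-3-(dimethylamino)prop-2-en-1-one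
Conditions: Me2NCH(OMe)2 (1.5 equiv), toluene, 80 °C
Reagents that add atoms: N,N-dimethylformamide dimethyl acetal, COC(OC)N(C)C
Why: Condensation of the methyl ketone with the amide acetal (enaminone formation) should give the E enaminone, the chelated ortho phenols resisting O-methylation at this temperature.

Step 3
Reactants: 3 (E)-1-[2,6-dihydroxy-4-(methoxymethoxy)phenyl]-3-(dimethylamino)prop-2-en-1-one
Product: 4 5-hydroxy-3-iodo-7-(methoxymethoxy)chromen-4-one
Conditions: I2 (1.05 equiv), pyridine (1.1 equiv), CHCl3, rt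
Reagents that add atoms: iodine, II
Why: Iodine-mediated enaminone cyclisation (iodination of the enaminone α-carbon, attack of an ortho phenol on the iminium carbon, loss of dimethylamine) closes ring C as a 3-iodochromone, and because the two ortho phenols are equivalent only one chromone can form.

Step 4
Reactants: 5 5-bromo-2,3-dihydroxybenzaldehyde
Product: 6 5-bromo-2-hydroxy-3-(methoxymethoxy)benzaldehyde
Conditions: NaH (2.2 equiv), DMF, 0 °C; MOMCl (1.0 equiv)
Reagents that add atoms: chloromethyl methyl ether, COCCl
Why: In the dianion the 3-phenoxide is not conjugated with the formyl group and is the more nucleophilic oxygen, so Williamson O-alkylation with one equivalent of the chloromethyl ether should give the 3-O-MOM ether and leave the chelated 2-OH free.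

Step 5
Reactants: 6 5-bromo-2-hydroxy-3-(methoxymethoxy)benzaldehyde
Product: 7 2-hydroxy-3-(methoxymethoxy)-5-(4,4,5,5-tetramethyl-1,3,2-dioxaborolan-2-yl)benzaldehyde
Conditions: B2pin2, PdCl2(dppf) (3 mol%), KOAc, 1,4-dioxane, 85 °C
Reagents that add atoms: bis(pinacolato)diboron, CC1(C)OB(OC1(C)C)B1OC(C)(C)C(C)(C)O1
Why: Miyaura borylation (oxidative addition of the aryl bromide to zerovalent palladium, acetate-assisted transmetalation from the diboron, reductive elimination) tolerates the chelated phenol, the aldehyde and the MOM ether.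

Step 6
Reactants: 4 5-hydroxy-3-iodo-7-(methoxymethoxy)chromen-4-one; 7 2-hydroxy-3-(methoxymethoxy)-5-(4,4,5,5-tetramethyl-1,3,2-dioxaborolan-2-yl)benzaldehyde
Product: 8 2-hydroxy-5-[5-hydroxy-7-(methoxymethoxy)-4-oxochromen-3-yl]-3-(methoxymethoxy)benzaldehyde
Conditions: PdCl2(dppf) (5 mol%), aq. Na2CO3 (3 equiv), DME, 80 °C
Reagents that add atoms: none
Why: Suzuki–Miyaura coupling forms the C3–C1' bond of the isoflavone, the 3-iodochromone being a vinylogous acyl iodide that adds readily to zerovalent palladium.

Step 7
Reactants: 8 2-hydroxy-5-[5-hydroxy-7-(methoxymethoxy)-4-oxochromen-3-yl]-3-(methoxymethoxy)benzaldehyde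
Product: 9 2-hydroxy-5-[5-hydroxy-6-iodo-7-(methoxymethoxy)-4-oxochromen-3-yl]-3-(methoxymethoxy)benzaldehyde
Conditions: BnMe3N ICl2 (1.05 equiv), CaCO3, CH2Cl2/MeOH, rt
Reagents that add atoms: benzyltrimethylammonium dichloroiodate, C[N+](C)(C)Cc1ccccc1.Cl[I-]Cl
Why: Electrophilic aromatic iodination should go to C6, the position ortho to the chelated 5-OH of a 5-hydroxy-7-alkoxychromone, while ring B is deactivated by its formyl group and has no free position ortho or para to its phenol, and calcium carbonate takes up the hydrogen chloride so that the MOM ethers survive.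

Step 8
Reactants: 9 2-hydroxy-5-[5-hydroxy-6-iodo-7-(methoxymethoxy)-4-oxochromen-3-yl]-3-(methoxymethoxy)benzaldehyde
Product: 10 5-hydroxy-3-[4-hydroxy-3-(hydroxymethyl)-5-(methoxymethoxy)phenyl]-6-iodo-7-(methoxymethoxy)chromen-4-one
Conditions: NaBH4 (1.0 equiv), THF/MeOH, 0 °C
Reagents that add atoms: none
Why: Borohydride reduction of the salicylaldehyde at 0 °C is much faster than hydride attack on the chelated chromone, and it is placed before the hydroxymethylation so that the sensitive ring A benzyl alcohol never meets hydride.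

Step 9
Reactants: 10 5-hydroxy-3-[4-hydroxy-3-(hydroxymethyl)-5-(methoxymethoxy)phenyl]-6-iodo-7-(methoxymethoxy)chromen-4-one
Product: 11 5-hydroxy-6-(hydroxymethyl)-3-[4-hydroxy-3-(hydroxymethyl)-5-(methoxymethoxy)phenyl]-7-(methoxymethoxy)chromen-4-one
Conditions: Bu3SnCH2OH (1.5 equiv), Pd(PPh3)4 (10 mol%), 1,4-dioxane, 80–90 °C
Reagents that add atoms: (tributylstannyl)methanol, CCCC[Sn](CCCC)(CCCC)CO
Why: Stille coupling of the aryl iodide with (tributylstannyl)methanol transfers the hydroxymethyl group to C6 under neutral conditions, which gives the second ortho-hydroxybenzyl alcohol without a reduction step.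

Step 10
Reactants: 11 5-hydroxy-6-(hydroxymethyl)-3-[4-hydroxy-3-(hydroxymethyl)-5-(methoxymethoxy)phenyl]-7-(methoxymethoxy)chromen-4-one; 12 (2-methylprop-1-en-1-yl)boronic acid
Product: 15 5-hydroxy-3-[4-hydroxy-3-(methoxymethoxy)-5-(3-methylbut-2-en-1-yl)phenyl]-7-(methoxymethoxy)-6-(3-methylbut-2-en-1-yl)chromen-4-one, via bis(alkenyldioxaborin) 13 (not isolated), via boron-bound bis(ortho-quinone methide) 14 (not isolated)
Conditions: 12 (3 equiv), 4 Å MS, toluene/1,4-dioxane (4:1), 0.01 M, rt then 90 °C
Reagents that add atoms: none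
Why: Each ortho-hydroxybenzyl alcohol (O5/6-CH2OH on ring A, O4'/5'-CH2OH on ring B) condenses with 12 to a 2-alkenyl-4H-1,3,2-dioxaborin (13); heating ionises each benzylic C–O bond to a boron-bound ortho-quinone methide (14), and the 2-methylprop-1-enyl group shifts from boron to the exocyclic CH2 through a six-membered transition state, which restores the arene and forms C1''–C2'' and C1'''–C2'''. The closest known reaction types are the ortho-specific alkylation of phenols through 1,3,2-benzodioxaborins and the 1,4-addition of alkenylboronic acids or boronates to ortho-quinone methides generated from ortho-hydroxybenzyl alcohols or their ethers. No ring is closed and no stereocentre is formed, and the new olefins carry two identical methyl groups, so no alkene geometry arises. The step needs C-alkylation at the two benzylic carbons in preference to attack at the chromone C2, to O-alkylation and to capture of the ring A quinone methide by C8 of a second molecule; delivery of the alkenyl group inside the boron–phenoxide ion pair, high dilution and an excess of 12 should secure this. The MOM groups on O7 and O3' leave one phenol/CH2OH pair per ring for boron and prevent a catechol boronate on ring B. The medium is neutral, so the new prenyl groups should not cyclise onto the neighbouring phenols.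

Step 11
Reactants: 15 5-hydroxy-3-[4-hydroxy-3-(methoxymethoxy)-5-(3-methylbut-2-en-1-yl)phenyl]-7-(methoxymethoxy)-6-(3-methylbut-2-en-1-yl)chromen-4-one
Product: 16 isoangustone A, 3-[3,4-dihydroxy-5-(3-methylbut-2-en-1-yl)phenyl]-5,7-dihydroxy-6-(3-methylbut-2-en-1-yl)chromen-4-one
Conditions: aq. HCl (3 M)/MeOH (1:10), rt to 40 °C
Reagents that add atoms: none
Why: Acid-catalysed acetal cleavage (transacetalisation to methanol) removes both aryl MOM ethers under conditions mild enough that the ortho-prenylphenols should not cyclise to chromans.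

**Compound list**

1 | 1-(2,4,6-trihydroxyphenyl)ethanone | CC(=O)c1c(O)cc(O)cc1O | starting material
2 | 1-[2,6-dihydroxy-4-(methoxymethoxy)phenyl]ethanone | CC(=O)c1c(O)cc(OCOC)cc1O | intermediate
3 | (E)-1-[2,6-dihydroxy-4-(methoxymethoxy)phenyl]-3-(dimethylamino)prop-2-en-1-one | CN(C)/C=C/C(=O)c1c(O)cc(OCOC)cc1O | intermediate
4 | 5-hydroxy-3-iodo-7-(methoxymethoxy)chromen-4-one | O=c1c(I)coc2cc(OCOC)cc(O)c12 | intermediate
5 | 5-bromo-2,3-dihydroxybenzaldehyde | O=Cc1cc(Br)cc(O)c1O | starting material
6 | 5-bromo-2-hydroxy-3-(methoxymethoxy)benzaldehyde | O=Cc1cc(Br)cc(OCOC)c1O | intermediate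
7 | 2-hydroxy-3-(methoxymethoxy)-5-(4,4,5,5-tetramethyl-1,3,2-dioxaborolan-2-yl)benzaldehyde | O=Cc1cc(B2OC(C)(C)C(C)(C)O2)cc(OCOC)c1O | intermediate
8 | 2-hydroxy-5-[5-hydroxy-7-(methoxymethoxy)-4-oxochromen-3-yl]-3-(methoxymethoxy)benzaldehyde | O=Cc1cc(-c2coc3cc(OCOC)cc(O)c3c2=O)cc(OCOC)c1O | intermediate
9 | 2-hydroxy-5-[5-hydroxy-6-iodo-7-(methoxymethoxy)-4-oxochromen-3-yl]-3-(methoxymethoxy)benzaldehyde | O=Cc1cc(-c2coc3cc(OCOC)c(I)c(O)c3c2=O)cc(OCOC)c1O | intermediate
10 | 5-hydroxy-3-[4-hydroxy-3-(hydroxymethyl)-5-(methoxymethoxy)phenyl]-6-iodo-7-(methoxymethoxy)chromen-4-one | OCc1cc(-c2coc3cc(OCOC)c(I)c(O)c3c2=O)cc(OCOC)c1O | intermediate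
11 | 5-hydroxy-6-(hydroxymethyl)-3-[4-hydroxy-3-(hydroxymethyl)-5-(methoxymethoxy)phenyl]-7-(methoxymethoxy)chromen-4-one (key-step precursor) | OCc1cc(-c2coc3cc(OCOC)c(CO)c(O)c3c2=O)cc(OCOC)c1O | intermediate
12 | (2-methylprop-1-en-1-yl)boronic acid | CC(C)=CB(O)O | starting material
13 | bis(alkenyldioxaborin): 11 with O5/6-CH2O and O4'/5'-CH2O each bridged by B–CH=C(CH3)2 | CC(C)=CB1OCc2cc(cc(OCOC)c2O1)-c1coc2cc(OCOC)c3COB(C=C(C)C)Oc3c2c1=O | intermediate (not isolated)
14 | boron-bound bis(ortho-quinone methide), drawn with both rings ionised although they need not ionise at the same time | O=C1C(C3=CC(=C)C(=[O+]B([O-])C=C(C)C)C(OCOC)=C3)=COC2=C1C(=[O+]B([O-])C=C(C)C)C(=C)C(OCOC)=C2 | intermediate (not isolated)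
15 | 5-hydroxy-3-[4-hydroxy-3-(methoxymethoxy)-5-(3-methylbut-2-en-1-yl)phenyl]-7-(methoxymethoxy)-6-(3-methylbut-2-en-1-yl)chromen-4-one (key-step product) | CC(C)=CCc1cc(-c2coc3cc(OCOC)c(CC=C(C)C)c(O)c3c2=O)cc(OCOC)c1O | intermediate
16 | isoangustone A | CC(C)=CCc1cc(-c2coc3cc(O)c(CC=C(C)C)c(O)c3c2=O)cc(O)c1O | target

**Step count and risks**

Total steps: 11. Longest linear sequence: 9 (steps 1–3 and 6–11, from 1); the ring B branch (steps 4–5) joins at step 6.

Three steps most likely to fail:

1. Step 10 (key step). Ionisation of the ring B dioxaborin may be too slow at temperatures where the ring A quinone methide already oligomerises through C8 of a second molecule, or chelation of boron between O5 and the C4 carbonyl may hold ring A in an unreactive tetracoordinate state. The fallback sets out from 11 and returns at 15. Heating 11 in ethanol in a sealed vessel at about 110 °C (thermal solvolysis through the quinone methides) should give 6-(ethoxymethyl)-3-[3-(ethoxymethyl)-4-hydroxy-5-(methoxymethoxy)phenyl]-5-hydroxy-7-(methoxymethoxy)chromen-4-one F1. Separately, 12 is esterified with propan-2-ol over molecular sieves to diisopropyl (2-methylprop-1-en-1-yl)boronate F2. F1 and F2 with 20 mol% of 3,3'-dibromo-1,1'-bi-2-naphthol in toluene at 60–80 °C should give 15 by the known biphenol-catalysed addition of alkenylboronates to ortho-quinone methides released from ortho-(alkoxymethyl)phenols, that is, exchange catalysis on a boronate ester instead of a stoichiometric dioxaborin.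

2. Step 9. Transmetalation at the doubly ortho-substituted C6–palladium centre may be slow, so that protodeiodination competes, and the product may self-condense thermally during the coupling. The fallback sets out from 8 and returns at 11 without iodide or tin. NaBH4 at 0 °C reduces 8 to 5-hydroxy-3-[4-hydroxy-3-(hydroxymethyl)-5-(methoxymethoxy)phenyl]-7-(methoxymethoxy)chromen-4-one F3. Phenylboronic acid, paraformaldehyde and catalytic propionic acid in toluene with removal of water (boronic-acid-templated ortho-specific hydroxymethylation of phenols) should deliver formaldehyde to C6, the only carbon ortho to the boron-bound O5, and at the same time esterify the ring B diol, giving the bis(2-phenyl-4H-1,3,2-dioxaborin) F4. Transesterification with pinacol in THF at room temperature then frees 11.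

3. Step 7. Iodination may also occur para to O5 at C8, or twice, which would give regioisomeric or over-iodinated material. The fallback fixes the position of the carbon by construction; it sets out from 2 and returns at 11.
   - N-Iodosuccinimide in DMF at 0 °C iodinates one of the two equivalent ring positions of 2 to give 1-[2,6-dihydroxy-3-iodo-4-(methoxymethoxy)phenyl]ethanone F5.
   - Stille coupling with (tributylstannyl)methanol gives 1-[2,6-dihydroxy-3-(hydroxymethyl)-4-(methoxymethoxy)phenyl]ethanone F6.
   - 2-Methoxypropene with catalytic pyridinium p-toluenesulfonate ties the CH2OH to its only free neighbouring phenol as 1-[7-hydroxy-5-(methoxymethoxy)-2,2-dimethyl-4H-1,3-benzodioxin-8-yl]ethanone F7, which leaves a single phenol able to close the pyranone.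
   - The amide acetal gives the enaminone (E)-3-(dimethylamino)-1-[7-hydroxy-5-(methoxymethoxy)-2,2-dimethyl-4H-1,3-benzodioxin-8-yl]prop-2-en-1-one F8.
   - Iodine and pyridine close it to 3-iodo-7-(methoxymethoxy)chromen-4-one bridged from O5 to the 6-CH2O by an isopropylidene acetal F9.
   - Suzuki–Miyaura coupling with 7 gives the corresponding isoflavone aldehyde F10, and NaBH4 gives the ring B benzyl alcohol F11.
   - Aqueous acetic acid in THF at 40 °C cleaves the isopropylidene acetal in the presence of the aryl MOM ethers and gives 11.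

**Further compounds**

F1 | step 10 | 6-(ethoxymethyl)-3-[3-(ethoxymethyl)-4-hydroxy-5-(methoxymethoxy)phenyl]-5-hydroxy-7-(methoxymethoxy)chromen-4-one | CCOCc1cc(-c2coc3cc(OCOC)c(COCC)c(O)c3c2=O)cc(OCOC)c1O
F2 | step 10 | diisopropyl (2-methylprop-1-en-1-yl)boronate | CC(C)=CB(OC(C)C)OC(C)C
F3 | step 9 | 5-hydroxy-3-[4-hydroxy-3-(hydroxymethyl)-5-(methoxymethoxy)phenyl]-7-(methoxymethoxy)chromen-4-one | OCc1cc(-c2coc3cc(OCOC)cc(O)c3c2=O)cc(OCOC)c1O
F4 | step 9 | bis(2-phenyl-4H-1,3,2-dioxaborin) of 11 (B–Ph bridging O5/6-CH2O and O4'/5'-CH2O) | c1ccccc1B1OCc2cc(cc(OCOC)c2O1)-c1coc2cc(OCOC)c3COB(c4ccccc4)Oc3c2c1=O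
F5 | step 7 | 1-[2,6-dihydroxy-3-iodo-4-(methoxymethoxy)phenyl]ethanone | CC(=O)c1c(O)cc(OCOC)c(I)c1O
F6 | step 7 | 1-[2,6-dihydroxy-3-(hydroxymethyl)-4-(methoxymethoxy)phenyl]ethanone | CC(=O)c1c(O)cc(OCOC)c(CO)c1O
F7 | step 7 | 1-[7-hydroxy-5-(methoxymethoxy)-2,2-dimethyl-4H-1,3-benzodioxin-8-yl]ethanone | CC(=O)c1c(O)cc(OCOC)c2COC(C)(C)Oc12
F8 | step 7 | (E)-3-(dimethylamino)-1-[7-hydroxy-5-(methoxymethoxy)-2,2-dimethyl-4H-1,3-benzodioxin-8-yl]prop-2-en-1-one | CN(C)/C=C/C(=O)c1c(O)cc(OCOC)c2COC(C)(C)Oc12
F9 | step 7 | 3-iodo-7-(methoxymethoxy)chromen-4-one with O5 and the 6-CH2O bridged as an isopropylidene acetal | O=c1c(I)coc2cc(OCOC)c3COC(C)(C)Oc3c12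
F10 | step 7 | 2-hydroxy-3-(methoxymethoxy)-5-(acetonide-bridged 7-(methoxymethoxy)-4-oxochromen-3-yl)benzaldehyde | O=Cc1cc(-c2coc3cc(OCOC)c4COC(C)(C)Oc4c3c2=O)cc(OCOC)c1O
F11 | step 7 | 3-[4-hydroxy-3-(hydroxymethyl)-5-(methoxymethoxy)phenyl]-7-(methoxymethoxy)chromen-4-one with O5 and the 6-CH2O bridged as an isopropylidene acetal | OCc1cc(-c2coc3cc(OCOC)c4COC(C)(C)Oc4c3c2=O)cc(OCOC)c1O
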